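**Retrosynthetic overview**
- Last step: the vinyl chloride and the ring ketone are unveiled together from an (E)-alkenyl boronate whose ketone is still masked as its RAMP hydrazone (CuCl2).
- The ring-to-side-chain C–C bond and the C–B bond come from one three-component syn-carboboration of an N-propargyl amide with the 2-iodo ring hydrazone and B2pin2; the amide comes from ester aminolysis with propargylamine.
- Key disconnection: C5–C6 of the acyl chain, made by capture of a β-hydroxyalkyl radical (from (S)-2-pentyloxirane via its iodohydrin) by an (E)-alkenylnickel species from methyl (E)-5-bromopent-4-enoate; C7 comes from (S)-epichlorohydrin.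
- The ring methyl stereocentre is set by RAMP-hydrazone methylation of 2-iodo-3-methylcyclohex-2-enone; the hydrazone then serves as ketone protection for this easily epimerised centre.
- Rings: the only ring (the cyclohexenone) is bought preformed as 3-methylcyclohex-2-enone; no ring is formed in the route.

Assumption: RAMP is treated as a recoverable chiral auxiliary and B2pin2 as a reagent (neither leaves atoms in the target); the C=N geometry of hydrazones 15, 17 and 18 is not assigned.

**Step 1**
Reactants: 1 (S)-epichlorohydrin; 2 n-butylmagnesium chloride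
Product: 4 (S)-2-pentyloxirane, via (S)-1-chloroheptan-2-ol 3 (not isolated)
Conditions: n-BuMgCl (1.2 equiv), CuI (10 mol %), THF, −40 → 0 °C; then aq NaOH, Et2O, 25 °C
Reagents that add atoms: none
Why: Copper-catalysed Grignard opening of the epoxide at its CH2 carbon followed by base-induced ring closure of the chlorohydrin (Williamson-type) never touches the stereocentre, so the (S) centre of 1 becomes C7 of the target.

**Step 2**
Reactants: 5 methyl pent-4-ynoate
Product: 7 methyl (4E)-5-bromopent-4-enoate, via alkenylzirconocene chloride 6 (not isolated)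
Conditions: Cp2Zr(H)Cl (1.2 equiv), THF, 25 °C, 30 min; then NBS (1.2 equiv), 0 °C
Reagents that add atoms: N-bromosuccinimide, O=C1CCC(=O)N1Br
Why: Schwartz hydrozirconation adds Zr–H syn with zirconium on the terminal carbon and bromodezirconation proceeds with retention, so only the (E)-alkenyl bromide forms.

**Step 3**
Reactants: 4 (S)-2-pentyloxirane; 7 methyl (4E)-5-bromopent-4-enoate
Product: 9 methyl (4E,7S)-7-hydroxydodec-4-enoate, via (S)-1-iodoheptan-2-ol 8 (not isolated)
Conditions: NiCl2(dme) (10 mol %), 2,2'-bipyridine (10 mol %), NaI (25 mol %), Et3N·HCl (1 equiv), Zn (2 equiv), DMPU, 25 °C; 4 in 1.5-fold excess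
Reagents that add atoms: none
Why: Key step, a nickel-catalysed reductive cross-electrophile coupling of an epoxide with an alkenyl halide under iodide co-catalysis: iodide opens 4 at the terminal carbon to 8, nickel abstracts iodine to give the primary β-hydroxyalkyl radical, and this radical is captured by the alkenylnickel bromide from 7 and reductively eliminated with retention of the (E) geometry; the C7 centre is next to, not at, the radical carbon and is kept.

**Step 4**
Reactants: 9 methyl (4E,7S)-7-hydroxydodec-4-enoate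
Product: 10 methyl (4E,7S)-7-methoxydodec-4-enoate
Conditions: MeI (10 equiv), Ag2O (3 equiv), 4 Å molecular sieves, Et2O, 35 °C, dark
Reagents that add atoms: iodomethane, CI
Why: Purdie methylation under neutral conditions etherifies the secondary alcohol without touching the ester, the alkene or the stereocentre.

**Step 5**
Reactants: 10 methyl (4E,7S)-7-methoxydodec-4-enoate; 11 propargylamine
Product: 12 (4E,7S)-7-methoxy-N-(prop-2-yn-1-yl)dodec-4-enamide
Conditions: propargylamine (3 equiv), 1,5,7-triazabicyclo[4.4.0]dec-5-ene (0.3 equiv), THF, 60 °C, sealed tube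
Reagents that add atoms: none
Why: Guanidine-catalysed aminolysis of a methyl ester by a primary amine gives the amide directly, saving a hydrolysis and a coupling step; the skipped alkene cannot move into conjugation under these conditions.

**Step 6**
Reactants: 13 3-methylcyclohex-2-en-1-one
Product: 14 2-iodo-3-methylcyclohex-2-en-1-one
Conditions: I2 (2 equiv), pyridine/CH2Cl2 (1:1), 0 → 25 °C
Reagents that add atoms: iodine, II
Why: Johnson α-iodination of an enone (conjugate addition of pyridine, iodination of the enolate, elimination) gives the known 2-iodoenone.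

**Step 7**
Reactants: 14 2-iodo-3-methylcyclohex-2-en-1-one
Product: 15 (2R)-N-(2-iodo-3-methylcyclohex-2-en-1-ylidene)-2-(methoxymethyl)pyrrolidin-1-amine
Conditions: RAMP (1.1 equiv), TsOH·H2O (5 mol %), cyclohexane, reflux, Dean–Stark
Reagents that add atoms: RAMP, (2R)-1-amino-2-(methoxymethyl)pyrrolidine, COC[C@H]1CCCN1N
Why: Acid-catalysed hydrazone condensation; an N,N-disubstituted hydrazine cannot close to a pyrazoline, so only the hydrazone forms.

**Step 8**
Reactants: 15 (2R)-N-(2-iodo-3-methylcyclohex-2-en-1-ylidene)-2-(methoxymethyl)pyrrolidin-1-amine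
Product: 17 (2R)-N-[(6S)-2-iodo-3,6-dimethylcyclohex-2-en-1-ylidene]-2-(methoxymethyl)pyrrolidin-1-amine, via lithium azaenolate 16 (not isolated)
Conditions: LiN(i-Pr)2 (1.1 equiv), THF, −78 → 0 °C; then MeI (1.5 equiv), −100 → −78 °C
Reagents that add atoms: iodomethane, CI
Why: Enders RAMP-hydrazone alkylation: the only α-CH2 (C6) is deprotonated to the chelated azaenolate and MeI attacks the face dictated by the auxiliary; since SAMP gives (R)-2-methylcyclohexanone, RAMP is expected to give (S) at C6 (the sense should be confirmed on first run).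

**Step 9**
Reactants: 12 (4E,7S)-7-methoxy-N-(prop-2-yn-1-yl)dodec-4-enamide; 17 (2R)-N-[(6S)-2-iodo-3,6-dimethylcyclohex-2-en-1-ylidene]-2-(methoxymethyl)pyrrolidin-1-amine
Product: 18 (4E,7S)-N-{(2E)-2-[(5S)-6-{[(2R)-2-(methoxymethyl)pyrrolidin-1-yl]imino}-2,5-dimethylcyclohex-1-en-1-yl]-3-(4,4,5,5-tetramethyl-1,3,2-dioxaborolan-2-yl)prop-2-en-1-yl}-7-methoxydodec-4-enamide
Conditions: B2pin2 (1.3 equiv), CuCl (10 mol %), Xantphos (10 mol %), Pd(dba)2 (5 mol %), XPhos (10 mol %), LiOt-Bu (1.5 equiv), THF, 25 °C
Reagents that add atoms: bis(pinacolato)diboron, CC1(C)OB(OC1(C)C)B1OC(C)(C)C(C)(C)O1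
Why: Proposed new method: LCu–Ot-Bu and B2pin2 give LCu–Bpin, which adds syn across the terminal alkyne of 12 with boron on the terminal carbon and copper on the internal carbon; zerovalent palladium inserts into the carbon–iodine bond of 17, and copper-to-palladium transmetalation followed by reductive elimination joins the ring to the internal carbon with ring and boron cis (the E boronate that becomes the E chloride); the hydrazone keeps the alkoxide from epimerising C6; the closest known reaction type is the cooperative copper/palladium-catalysed aryl- and allylboration of alkynes.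

**Step 10**
Reactants: 18 (the alkenyl boronate hydrazone of step 9)
Product: 20 (4E,7S)-N-{(2E)-3-chloro-2-[(5S)-2,5-dimethyl-6-oxocyclohex-1-en-1-yl]prop-2-en-1-yl}-7-methoxydodec-4-enamide, via keto alkenyl boronate 19 (not isolated)
Conditions: CuCl2·2H2O (6 equiv), THF/MeOH/H2O (2:2:1), 23 °C, 2 h, then 60 °C
Reagents that add atoms: copper dichloride, Cl[Cu]Cl; water, O
Why: CuCl2 in aqueous THF hydrolyses RAMP hydrazones without racemisation (Enders cleavage) and on warming converts alkenyl pinacol boronates into alkenyl chlorides with retention (copper-mediated halodeboronation), so ketone and (E)-chloride are released together and the labile C6 centre is exposed only in this last operation.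

**Compound list**
1 | (S)-epichlorohydrin, (2S)-2-(chloromethyl)oxirane | ClC[C@@H]1CO1 | starting material
2 | n-butylmagnesium chloride | CCCC[Mg]Cl | starting material
3 | (S)-1-chloroheptan-2-ol | CCCCC[C@H](O)CCl | intermediate (not isolated)
4 | (S)-2-pentyloxirane | CCCCC[C@H]1CO1 | intermediate
5 | methyl pent-4-ynoate | COC(=O)CCC#C | starting material
6 | chlorobis(cyclopentadienyl)[(1E)-5-methoxy-5-oxopent-1-en-1-yl]zirconium | COC(=O)CC/C=C/[Zr](Cl)(C1C=CC=C1)C1C=CC=C1 | intermediate (not isolated)
7 | methyl (4E)-5-bromopent-4-enoate | COC(=O)CC/C=C/Br | intermediate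
8 | (S)-1-iodoheptan-2-ol | CCCCC[C@H](O)CI | intermediate (not isolated)
9 | methyl (4E,7S)-7-hydroxydodec-4-enoate | CCCCC[C@H](O)C/C=C/CCC(=O)OC | intermediate
10 | methyl (4E,7S)-7-methoxydodec-4-enoate | CCCCC[C@@H](C/C=C/CCC(=O)OC)OC | intermediate
11 | propargylamine (prop-2-yn-1-amine) | NCC#C | starting material
12 | (4E,7S)-7-methoxy-N-(prop-2-yn-1-yl)dodec-4-enamide | CCCCC[C@@H](C/C=C/CCC(=O)NCC#C)OC | intermediate
13 | 3-methylcyclohex-2-en-1-one | CC1=CC(=O)CCC1 | starting material
14 | 2-iodo-3-methylcyclohex-2-en-1-one | CC1=C(I)C(=O)CCC1 | intermediate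
15 | (2R)-N-(2-iodo-3-methylcyclohex-2-en-1-ylidene)-2-(methoxymethyl)pyrrolidin-1-amine | COC[C@H]1CCCN1N=C1CCCC(C)=C1I | intermediate
16 | lithium azaenolate of 15 (N-lithio, C1=C6 double bond) | COC[C@H]1CCCN1N([Li])C1=CCCC(C)=C1I | intermediate (not isolated)
17 | (2R)-N-[(6S)-2-iodo-3,6-dimethylcyclohex-2-en-1-ylidene]-2-(methoxymethyl)pyrrolidin-1-amine | COC[C@H]1CCCN1N=C1C(I)=C(C)CC[C@@H]1C | intermediate
18 | (4E,7S)-N-{(2E)-2-[(5S)-6-{[(2R)-2-(methoxymethyl)pyrrolidin-1-yl]imino}-2,5-dimethylcyclohex-1-en-1-yl]-3-(4,4,5,5-tetramethyl-1,3,2-dioxaborolan-2-yl)prop-2-en-1-yl}-7-methoxydodec-4-enamide | CCCCC[C@@H](C/C=C/CCC(=O)NC/C(=C/B1OC(C)(C)C(C)(C)O1)C1=C(C)CC[C@H](C)C1=NN1CCC[C@@H]1COC)OC | intermediate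
19 | (4E,7S)-N-{(2E)-2-[(5S)-2,5-dimethyl-6-oxocyclohex-1-en-1-yl]-3-(4,4,5,5-tetramethyl-1,3,2-dioxaborolan-2-yl)prop-2-en-1-yl}-7-methoxydodec-4-enamide | CCCCC[C@@H](C/C=C/CCC(=O)NC/C(=C/B1OC(C)(C)C(C)(C)O1)C1=C(C)CC[C@H](C)C1=O)OC | intermediate (not isolated)
20 | (4E,7S)-N-{(2E)-3-chloro-2-[(5S)-2,5-dimethyl-6-oxocyclohex-1-en-1-yl]prop-2-en-1-yl}-7-methoxydodec-4-enamide | CCCCC[C@@H](C/C=C/CCC(=O)NC/C(=C/Cl)C1=C(C)CC[C@H](C)C1=O)OC | target

**Step count**
Total: 10 steps. Longest linear sequence: 6 steps (1 → 4 → 9 → 10 → 12 → 18 → 20; steps 1, 3, 4, 5, 9, 10).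

**Three steps most likely to fail**

Step 9 (three-component carboboration). The risks are Sonogashira-type coupling of the terminal alkyne, protonation of the alkenylcopper by the amide N–H, and wrong regiochemistry of borylcupration. The fallback sets out from 12 (and uses 17) and comes back at 20; it puts the chlorine on first and closes with a neutral Stille coupling. Compound 12 is chlorinated at the alkyne terminus (NCS, AgOAc cat., acetone) to (4E,7S)-N-(3-chloroprop-2-yn-1-yl)-7-methoxydodec-4-enamide F1. Palladium-catalysed hydrobromination (Pd(OAc)2 cat., LiBr, AcOH; trans-bromopalladation then protonolysis) gives (4E,7S)-N-[(2Z)-2-bromo-3-chloroprop-2-en-1-yl]-7-methoxydodec-4-enamide F2, with bromine cis to chlorine. Selective stannylation of the carbon–bromine bond (Me3SnSnMe3, Pd(PPh3)4, toluene, 80 °C) gives (4E,7S)-N-[(2Z)-3-chloro-2-(trimethylstannyl)prop-2-en-1-yl]-7-methoxydodec-4-enamide F3. In parallel 17 is hydrolysed (saturated aqueous oxalic acid, Et2O) to (6S)-2-iodo-3,6-dimethylcyclohex-2-en-1-one F4. Stille coupling of F3 with F4 (Pd2(dba)3, AsPh3, CuI, NMP, 23 °C) proceeds with retention and gives 20 directly, bypassing 18, 19 and step 10.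

Step 10 (one-pot hydrazone cleavage and chlorodeboronation). The risks are partial epimerisation of C6 in warm acidic copper solution and slow halodeboronation of the hindered boronate. The fallback sets out from 18 and comes back at 20; it replaces the hot copper step by a room-temperature ipso-chlorination. Compound 18 is hydrolysed with saturated aqueous oxalic acid/Et2O and 19 is isolated. KHF2 in MeOH/H2O converts it into potassium {(1E)-2-[(5S)-2,5-dimethyl-6-oxocyclohex-1-en-1-yl]-3-[(4E,7S)-7-methoxydodec-4-enamido]prop-1-en-1-yl}trifluoroborate F5. NaCl with TsN(Cl)Na in THF/H2O at 0 °C then gives 20 with retention.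

Step 3 (radical epoxide–alkenyl bromide coupling). The risks are reductive deoxygenation of the epoxide, alkenyl homocoupling, and low turnover with the alkenyl bromide. The fallback sets out from 4 and comes back at 10; it keeps the radical C5–C6 bond formation but uses a preformed, already methylated radical precursor. Compound 4 is opened with LiI/AcOH in THF and 8 is isolated. Methylation with Me3OBF4 and 1,8-bis(dimethylamino)naphthalene in CH2Cl2 gives (2S)-1-iodo-2-methoxyheptane F6. Nickel-catalysed alkyl–alkenyl reductive coupling of F6 with 7 (NiBr2(dme), 4,4'-di-tert-butyl-2,2'-bipyridine, Mn, DMPU, 25 °C) gives 10 directly, skipping 9 and step 4.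

**Further compounds**
F1 | step 9 | (4E,7S)-N-(3-chloroprop-2-yn-1-yl)-7-methoxydodec-4-enamide | CCCCC[C@@H](C/C=C/CCC(=O)NCC#CCl)OC
F2 | step 9 | (4E,7S)-N-[(2Z)-2-bromo-3-chloroprop-2-en-1-yl]-7-methoxydodec-4-enamide | CCCCC[C@@H](C/C=C/CCC(=O)NC/C(Br)=C/Cl)OC
F3 | step 9 | (4E,7S)-N-[(2Z)-3-chloro-2-(trimethylstannyl)prop-2-en-1-yl]-7-methoxydodec-4-enamide | CCCCC[C@@H](C/C=C/CCC(=O)NC/C(=C/Cl)[Sn](C)(C)C)OC
F4 | step 9 | (6S)-2-iodo-3,6-dimethylcyclohex-2-en-1-one | C[C@H]1CCC(C)=C(I)C1=O
F5 | step 10 | potassium {(1E)-2-[(5S)-2,5-dimethyl-6-oxocyclohex-1-en-1-yl]-3-[(4E,7S)-7-methoxydodec-4-enamido]prop-1-en-1-yl}trifluoroborate | CCCCC[C@@H](C/C=C/CCC(=O)NC/C(=C/[B-](F)(F)F)C1=C(C)CC[C@H](C)C1=O)OC.[K+]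
F6 | step 3 | (2S)-1-iodo-2-methoxyheptane | CCCCC[C@H](OC)CI
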